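The ring carbons are numbered C-1 to C-10: C-6 is the tiglate carbon and C-10 the methyl-bearing carbon of the E olefin. The ten-membered ring is read as a cyclopentane (C-6 to C-10) fused to a cycloheptene (C-10, C-1 to C-6) that lacks only the shared C-6–C-10 bond. Grob fragmentation of that trans-fused bicycle, with the tertiary C-6 alkoxide pushing and a C-1 mesylate leaving, cuts this bond. In one operation it delivers the C-6 ketone, the E C-1=C-10 olefin and the ten-membered ring. The Z C-3=C-4 olefin and the all-cis C-7, C-8, C-9 substituents are set beforehand on the small rings. The precursor is a hydroazulenol mesylate with a C-2 dioxolane and silyl-protected O-8, O-9 and O-12.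

Key step: step 17

Remark on numbering: germacrane numbering is used throughout. C-2 is the ring ketone, C-3=C-4 the Z olefin (C-15 on C-4), C-5 the CH2, C-7 bears the arm C-11(=C-13)–C-12, C-8 carries the lactone oxygen, C-9 the carbinol, and C-14 is the methyl on C-10. In the cyclopentenone intermediates, ring C-1 to C-5 correspond to C-6, C-7, C-8, C-9, C-10.

Remark on the precursor: C-1, C-6 and C-10 become trigonal in step 17, so their configuration is a free design element. It is chosen so that the C-10 side chain, O-9, O-8, the C-7 arm and the C-6 hydroxyl lie on one face of the cyclopentane, with C-14 and C-5 on the other. Every group can then enter under steric or hydroxyl direction, the ring fusion is trans, and the C-1 mesylate ends cis to the angular methyl, which is the relation that leads to the E olefin. C-7 is created only after C-6 has stopped being a ketone, so it cannot epimerise on the five-membered ring. The diol is carried as two silyl ethers.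

Assumption: (S)-4-(tert-butyldimethylsilyloxy)cyclopent-2-en-1-one, methyl 3-bromo-2-oxobutanoate, 2-bromoprop-2-en-1-ol, tiglic acid and 2-methylallylmagnesium chloride solution are taken as purchasable.

Step 1
Reactants: 1 methyl 3-bromo-2-oxobutanoate (racemic)
Product: 2 methyl 2-(1-bromoethyl)-1,3-dioxolane-2-carboxylate (racemic)
Conditions: HOCH2CH2OH, p-TsOH (cat.), benzene, reflux, Dean–Stark
Reagents that add atoms: ethane-1,2-diol, OCCO
Why: Acid-catalysed ketalisation with azeotropic removal of water should work because the ketone, flanked by an ester and a bromoalkyl group, is electrophilic and forms the dioxolane as pyruvate esters do.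

Step 2
Reactants: 2 methyl 2-(1-bromoethyl)-1,3-dioxolane-2-carboxylate
Product: 3 methyl 2-vinyl-1,3-dioxolane-2-carboxylate
Conditions: KOtBu, THF, 0 °C to rt
Reagents that add atoms: none
Why: E2 dehydrobromination can only give the vinyl group, since the methyl hydrogens are the only ones β to bromine and the ester has no α-hydrogen.

Step 3
Reactants: 3 methyl 2-vinyl-1,3-dioxolane-2-carboxylate
Product: 4 2-vinyl-1,3-dioxolane-2-carbaldehyde
Conditions: i-Bu2AlH (1.05 equiv), CH2Cl2, −78 °C; aq. potassium sodium tartrate
Reagents that add atoms: none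
Why: Partial reduction of an ester to the aldehyde works here because the α,α-dialkoxy ester gives a chelated tetrahedral aluminate that is stable at −78 °C and releases the non-enolisable aldehyde only on work-up.

Step 4
Reactants: 5 2-bromoprop-2-en-1-ol
Product: 6 (2-bromoallyloxy)(tert-butyl)dimethylsilane
Conditions: TBSCl, imidazole, DMF, rt
Reagents that add atoms: tert-butyldimethylsilyl chloride, CC(C)(C)[Si](C)(C)Cl
Why: Routine silylation of a primary allylic alcohol gives the protected C-11 to C-13 arm.

Step 5
Reactants: 7 (S)-4-(tert-butyldimethylsilyloxy)cyclopent-2-en-1-one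
Product: 8 (S)-4-(tert-butyldimethylsilyloxy)-2-iodocyclopent-2-en-1-one
Conditions: I2, pyridine/CH2Cl2, 0 °C to rt
Reagents that add atoms: iodine, II
Why: Johnson α-iodination of an enone (pyridine conjugate addition, iodination of the enolate, elimination) is established for this cyclopentenone and leaves the C-9 stereocentre untouched.

Step 6
Reactants: 8 (S)-4-(tert-butyldimethylsilyloxy)-2-iodocyclopent-2-en-1-one; 6 (2-bromoallyloxy)(tert-butyl)dimethylsilane
Product: 11 (S)-4-(tert-butyldimethylsilyloxy)-2-[3-(tert-butyldimethylsilyloxy)prop-1-en-2-yl]cyclopent-2-en-1-one, via alkenyllithium 9 (not isolated), via alkenylzinc chloride 10 (not isolated)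
Conditions: 6, t-BuLi (2 equiv), Et2O, −78 °C; ZnCl2, THF, −78 to 0 °C; then 8, Pd(PPh3)4 (5 mol %), THF, rt
Reagents that add atoms: none
Why: Negishi coupling of an α-iodoenone with an alkenylzinc reagent joins C-7 to C-11, and prompt transmetalation to zinc at −78 °C should forestall silyl migration in the lithio species.

Step 7
Reactants: 11 (S)-4-(tert-butyldimethylsilyloxy)-2-[3-(tert-butyldimethylsilyloxy)prop-1-en-2-yl]cyclopent-2-en-1-one; 4 2-vinyl-1,3-dioxolane-2-carbaldehyde
Product: 13 C-10 aldol adduct bearing a hydroxy(2-vinyl-1,3-dioxolan-2-yl)methyl group trans to O-9, via lithium dienolate 12 (not isolated)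
Conditions: LiN(i-Pr)2 (1.05 equiv), THF, −78 °C; then 4; AcOH, −78 °C
Reagents that add atoms: none
Why: Kinetic α′-deprotonation and aldol addition to the electron-poor, non-enolisable aldehyde should form the C-10–C-1 bond trans to the silyloxy group; the C-10 hydrogen is replaced in step 8 and the C-1 carbinol is oxidised in step 10, so either epimer converges (the anti-aldol isomer is drawn).

Step 8
Reactants: 13 C-10 aldol adduct
Product: 15 C-10 quaternary ketone with the C-14 methyl trans and the C-1 side chain cis to O-9, via dilithium alkoxide-enolate 14 (not isolated)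
Conditions: LiN(i-Pr)2 (2.3 equiv), THF, −78 to −40 °C; MeI, DMPU, −78 to −40 °C; AcOH, −78 °C
Reagents that add atoms: iodomethane, CI
Why: Enolate alkylation of the alkoxide-enolate dianion (Fráter–Seebach type) should be safe from retro-aldol because the alkoxide is already charged, and iodomethane should approach C-10 anti to the adjacent silyloxy group, which sets the quaternary centre with methyl trans and side chain cis to O-9.

Step 9
Reactants: 15 C-10 quaternary ketone
Product: 16 tertiary C-6 alcohol with the 2-methylallyl group cis to C-14 and the hydroxyl cis to the C-1 side chain and O-9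
Conditions: CH2=C(CH3)CH2MgCl (3 equiv), CeCl3, THF, −78 °C
Reagents that add atoms: 2-methylallylmagnesium chloride, CC(=C)C[Mg]Cl
Why: 1,2-Addition of an allylic Grignard reagent to the enone carbonyl should occur from the methyl face, because the magnesium alkoxide of the C-1 hydroxyl chelates the carbonyl on the face of the bulky side chain, which sets C-6.

Step 10
Reactants: 16 tertiary C-6 alcohol
Product: 17 C-1 ketone (β-hydroxy ketone)
Conditions: Dess–Martin periodinane, NaHCO3, CH2Cl2, 0 °C to rt
Reagents that add atoms: none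
Why: Dess–Martin oxidation touches only the secondary alcohol (the tertiary allylic alcohol is inert) and removes the uncontrolled C-1 centre, which is rebuilt in step 15.

Step 11
Reactants: 17 C-1 ketone
Product: 18 7,8-epoxide on the face of the C-6 hydroxyl and O-9
Conditions: VO(acac)2 (5 mol %), t-BuOOH (decane), CH2Cl2, 0 °C
Reagents that add atoms: tert-butyl hydroperoxide, CC(C)(C)OO
Why: Vanadium-catalysed hydroxyl-directed epoxidation should deliver oxygen from the tertiary allylic C-6 hydroxyl to its own face of the trisubstituted C-7=C-8 olefin, faster than to the homoallylic 1,1-disubstituted olefins, which sets O-8 cis to O-9.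

Step 12
Reactants: 18 7,8-epoxide
Product: 19 6,8-diol with H-7 trans to O-8 (C-10 chain, O-9, O-8, C-7 arm and C-6 hydroxyl all cis)
Conditions: Pd2(dba)3·CHCl3 (2.5 mol %), n-Bu3P (10 mol %), HCO2H, Et3N, 1,4-dioxane, rt
Reagents that add atoms: none
Why: Tsuji–Shimizu formate hydrogenolysis of an alkenyl oxirane should set C-7, since zerovalent palladium opens the allylic C-7–O bond from the face opposite oxygen and then passes hydride to the more substituted allyl terminus from its own face, so hydrogen replaces oxygen with inversion and the C-11 arm ends cis to O-8 with the 1,1-disubstituted olefin retained.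

Step 13
Reactants: 19 6,8-diol
Product: 20 8-O-tert-butyldimethylsilyl ether
Conditions: TBSOTf (1.2 equiv), 2,6-lutidine, CH2Cl2, −78 °C
Reagents that add atoms: tert-butyldimethylsilyl trifluoromethanesulfonate, CC(C)(C)[Si](C)(C)OS(=O)(=O)C(F)(F)F
Why: Silylation with the triflate should take the only secondary hydroxyl, the tertiary C-6 hydroxyl being unreactive at −78 °C and needed free later.

Step 14
Reactants: 20 8-O-tert-butyldimethylsilyl ether
Product: 21 trans-fused hydroazulenone (C-1 ketone, C-2 dioxolane, Z C-3=C-4, 6-hydroxy)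
Conditions: second-generation Grubbs catalyst (10 mol %), toluene (2 mM), 80 °C
Reagents that add atoms: none
Why: Ring-closing metathesis between the vinyl ketal and the 2-methylallyl group should close the seven-membered ring, in which the trisubstituted olefin is necessarily Z; the trans-disposed tethers on C-6 and C-10 give the trans ring fusion, and the more hindered C-11 olefin could only form a bridged ring.

Step 15
Reactants: 21 trans-fused hydroazulenone
Product: 22 1,6-diol with the C-1 hydroxyl trans to the C-6 hydroxyl and cis to C-14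
Conditions: Me4NBH(OAc)3 (5 equiv), AcOH/MeCN (1:1), −20 °C to rt
Reagents that add atoms: none
Why: Evans–Saksena directed reduction should set C-1, since the tertiary C-6 hydroxyl binds boron and delivers hydride to its own face of the β-ketone, giving the 1,3-anti diol with the C-1 hydroxyl equatorial and cis to the angular methyl.

Step 16
Reactants: 22 1,6-diol
Product: 23 C-1 mesylate (hydroazulenol mesylate)
Conditions: MsCl, Et3N, CH2Cl2, 0 °C
Reagents that add atoms: methanesulfonyl chloride, CS(=O)(=O)Cl
Why: Sulfonylation through the sulfene tolerates the hindered secondary alcohol and leaves the tertiary alcohol free, and triethylamine cannot form the alkoxide that would start the fragmentation.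

Step 17
Reactants: 23 C-1 mesylate (hydroazulenol mesylate)
Product: 25 (1(10)E,3Z)-cyclodecadien-6-one 2-ethylene ketal, via potassium alkoxide 24 (not isolated)
Conditions: KN(SiMe3)2 (1.05 equiv), THF, −78 to 0 °C; pH 7 phosphate buffer, −78 °C
Reagents that add atoms: none
Why: Deprotonation of the tertiary C-6 hydroxyl gives alkoxide 24, in which the oxygen lone pair, the C-6–C-10 bond and the C-1–O bond of the mesylate are anti-periplanar, so C-6 becomes the carbonyl, the C-6–C-10 bond breaks and its electrons expel methanesulfonate in one concerted Grob fragmentation. The closest known reaction type is the Wharton-type fragmentation of bicyclic 1,3-diol monosulfonates to cyclodecenones. No ring is closed by bond formation: the ten-membered ring appears by loss of the bond shared by the five- and seven-membered rings, a ring enlargement by fragmentation. No stereocentre is formed; the only new stereo-element is the C-1=C-10 olefin, whose E geometry follows from the C-1/C-10 relative configuration set in step 15 (mesylate cis to C-14, hence C-2 gauche to C-14 and anti to C-9 when the leaving group is anti to the breaking bond). The step needs fragmentation to outrun substitution, elimination and base-induced isomerisation of the β,γ-unsaturated ketone: the anti-periplanar geometry of the trans-fused bicycle, the fully substituted carbons on both sides of C-1 (no 1,2-elimination possible), the ketal that disfavours ionisation, and one equivalent of non-nucleophilic base with a cold buffered quench should secure this.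

Step 18
Reactants: 25 (1(10)E,3Z)-cyclodecadien-6-one 2-ethylene ketal
Product: 26 (6S)-alcohol
Conditions: (R)-2-methyl-CBS-oxazaborolidine (0.3 equiv), catecholborane (2 equiv), toluene, −78 °C
Reagents that add atoms: none
Why: Corey–Bakshi–Shibata reduction should set C-6 under reagent control, the catalyst binding the carbonyl lone pair on the side of the small C-5 methylene and away from the branched C-7 so that the (R)-catalyst gives the (6S)-alcohol, while the non-basic medium spares the β,γ-enone and the C-7 stereocentre.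

Step 19
Reactants: 26 (6S)-alcohol; 27 tiglic acid
Product: 29 6-O-tiglate, via mixed anhydride 28 (not isolated)
Conditions: 27, 2,4,6-Cl3C6H2COCl, Et3N, toluene, rt; then 26, DMAP, rt
Reagents that add atoms: none
Why: Yamaguchi esterification acylates the hindered secondary alcohol with retention at C-6, and the E acid is the stable isomer, so the olefin geometry is not at risk.

Step 20
Reactants: 29 6-O-tiglate
Product: 30 8,9,12-triol dienone
Conditions: 48% aq. HF, MeCN, 0 °C to rt
Reagents that add atoms: water, O
Why: Aqueous HF should remove the three silyl ethers and hydrolyse the doubly allylic dioxolane in one operation, giving the cross-conjugated dienone while the tiglate survives.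

Step 21
Reactants: 30 8,9,12-triol dienone
Product: 33 target CNP0230565.2, via hydroxy enal 31 (not isolated), via lactol 32 (not isolated)
Conditions: TEMPO (20 mol %), PhI(OAc)2 (2.5 equiv), CH2Cl2, rt
Reagents that add atoms: none
Why: TEMPO/PhI(OAc)2 oxidative lactonisation of a 2-methylene-1,4-diol should oxidise only the primary allylic alcohol, the enal then closing with the cis O-8 to the five-membered lactol, which is oxidised to the α-methylene lactone while the secondary C-9 hydroxyl is left alone.

Compound list
1 | methyl 3-bromo-2-oxobutanoate (racemic) | COC(=O)C(=O)C(C)Br | starting material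
2 | methyl 2-(1-bromoethyl)-1,3-dioxolane-2-carboxylate (racemic) | COC(=O)C1(C(C)Br)OCCO1 | intermediate
3 | methyl 2-vinyl-1,3-dioxolane-2-carboxylate | COC(=O)C1(C=C)OCCO1 | intermediate
4 | 2-vinyl-1,3-dioxolane-2-carbaldehyde | O=CC1(C=C)OCCO1 | intermediate
5 | 2-bromoprop-2-en-1-ol | OCC(Br)=C | starting material
6 | (2-bromoallyloxy)(tert-butyl)dimethylsilane | C=C(Br)CO[Si](C)(C)C(C)(C)C | intermediate
7 | (S)-4-(tert-butyldimethylsilyloxy)cyclopent-2-en-1-one | O=C1C=C[C@@H](O[Si](C)(C)C(C)(C)C)C1 | starting material
8 | (S)-4-(tert-butyldimethylsilyloxy)-2-iodocyclopent-2-en-1-one | O=C1C(I)=C[C@@H](O[Si](C)(C)C(C)(C)C)C1 | intermediate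
9 | [3-(tert-butyldimethylsilyloxy)prop-1-en-2-yl]lithium (not isolated) | [Li]C(=C)CO[Si](C)(C)C(C)(C)C | intermediate
10 | [3-(tert-butyldimethylsilyloxy)prop-1-en-2-yl]zinc chloride (not isolated) | Cl[Zn]C(=C)CO[Si](C)(C)C(C)(C)C | intermediate
11 | (S)-4-(tert-butyldimethylsilyloxy)-2-[3-(tert-butyldimethylsilyloxy)prop-1-en-2-yl]cyclopent-2-en-1-one | O=C1C(C(=C)CO[Si](C)(C)C(C)(C)C)=C[C@@H](O[Si](C)(C)C(C)(C)C)C1 | intermediate
12 | lithium cross-conjugated dienolate of 11 (not isolated) | [Li]OC1=C[C@H](O[Si](C)(C)C(C)(C)C)C=C1C(=C)CO[Si](C)(C)C(C)(C)C | intermediate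
13 | aldol adduct: 11 carrying at ring C-5 (C-10) a hydroxy(2-vinyl-1,3-dioxolan-2-yl)methyl group trans to the 4-silyloxy group; anti-aldol carbinol epimer drawn | O=C1C(C(=C)CO[Si](C)(C)C(C)(C)C)=C[C@@H](O[Si](C)(C)C(C)(C)C)[C@@H]1[C@H](O)C2(C=C)OCCO2 | intermediate
14 | dilithium alkoxide-enolate of 13 (not isolated) | [Li]OC1=C([C@H](O[Li])C2(C=C)OCCO2)[C@H](O[Si](C)(C)C(C)(C)C)C=C1C(=C)CO[Si](C)(C)C(C)(C)C | intermediate
15 | 5-methyl derivative of 13: quaternary C-10 with methyl trans and hydroxyalkyl chain cis to the C-9 silyloxy group | O=C1C(C(=C)CO[Si](C)(C)C(C)(C)C)=C[C@@H](O[Si](C)(C)C(C)(C)C)[C@@]1(C)[C@H](O)C2(C=C)OCCO2 | intermediate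
16 | tertiary C-6 alcohol: 1-(2-methylallyl)cyclopent-2-en-1-ol from 15, hydroxyl cis to the C-1 side chain and O-9, methallyl cis to C-14 | O[C@@]1(CC(C)=C)C(C(=C)CO[Si](C)(C)C(C)(C)C)=C[C@@H](O[Si](C)(C)C(C)(C)C)[C@@]1(C)[C@H](O)C2(C=C)OCCO2 | intermediate
17 | C-1 ketone of 16 (β-hydroxy ketone) | O[C@@]1(CC(C)=C)C(C(=C)CO[Si](C)(C)C(C)(C)C)=C[C@@H](O[Si](C)(C)C(C)(C)C)[C@@]1(C)C(=O)C2(C=C)OCCO2 | intermediate
18 | 7,8-epoxide of 17, oxirane cis to the C-6 hydroxyl and O-9 | O[C@@]1(CC(C)=C)[C@@]2(C(=C)CO[Si](C)(C)C(C)(C)C)O[C@H]2[C@@H](O[Si](C)(C)C(C)(C)C)[C@@]1(C)C(=O)C3(C=C)OCCO3 | intermediate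
19 | 6,8-diol: H-7 trans to O-8; C-10 acyl chain, O-9, O-8, C-7 arm and C-6 hydroxyl all cis | O[C@@]1(CC(C)=C)[C@@H](C(=C)CO[Si](C)(C)C(C)(C)C)[C@@H](O)[C@@H](O[Si](C)(C)C(C)(C)C)[C@@]1(C)C(=O)C2(C=C)OCCO2 | intermediate
20 | 8-O-tert-butyldimethylsilyl ether of 19 | O[C@@]1(CC(C)=C)[C@@H](C(=C)CO[Si](C)(C)C(C)(C)C)[C@@H](O[Si](C)(C)C(C)(C)C)[C@@H](O[Si](C)(C)C(C)(C)C)[C@@]1(C)C(=O)C2(C=C)OCCO2 | intermediate
21 | trans-fused hydroazulenone: cyclopentane C-6 to C-10 fused to cycloheptene with C-1 ketone, C-2 dioxolane, Z C-3=C-4, tertiary 6-hydroxyl | CC(C)(C)[Si](C)(C)O[C@@H]1[C@H](C(=C)CO[Si](C)(C)C(C)(C)C)[C@@]2(O)C/C(C)=C\C3(OCCO3)C(=O)[C@]2(C)[C@@H]1O[Si](C)(C)C(C)(C)C | intermediate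
22 | hydroazulene-1,6-diol: C-1 hydroxyl trans to the C-6 hydroxyl, cis to C-14 | CC(C)(C)[Si](C)(C)O[C@@H]1[C@H](C(=C)CO[Si](C)(C)C(C)(C)C)[C@@]2(O)C/C(C)=C\C3(OCCO3)[C@@H](O)[C@]2(C)[C@@H]1O[Si](C)(C)C(C)(C)C | intermediate
23 | hydroazulenol mesylate (C-1 methanesulfonate of 22) | CC(C)(C)[Si](C)(C)O[C@@H]1[C@H](C(=C)CO[Si](C)(C)C(C)(C)C)[C@@]2(O)C/C(C)=C\C3(OCCO3)[C@@H](OS(C)(=O)=O)[C@]2(C)[C@@H]1O[Si](C)(C)C(C)(C)C | intermediate
24 | potassium C-6 alkoxide of 23 (not isolated) | CC(C)(C)[Si](C)(C)O[C@@H]1[C@H](C(=C)CO[Si](C)(C)C(C)(C)C)[C@@]2(O[K])C/C(C)=C\C3(OCCO3)[C@@H](OS(C)(=O)=O)[C@]2(C)[C@@H]1O[Si](C)(C)C(C)(C)C | intermediate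
25 | (1(10)E,3Z)-cyclodecadien-6-one 2-ethylene ketal with 8,9-bis(silyloxy) groups and the silyloxy-isopropenyl arm on C-7 | CC(C)(C)[Si](C)(C)O[C@@H]1[C@H](C(=C)CO[Si](C)(C)C(C)(C)C)C(=O)C/C(C)=C\C2(OCCO2)/C=C(\C)[C@@H]1O[Si](C)(C)C(C)(C)C | intermediate
26 | (6S)-alcohol from 25 | CC(C)(C)[Si](C)(C)O[C@@H]1[C@H](C(=C)CO[Si](C)(C)C(C)(C)C)[C@@H](O)C/C(C)=C\C2(OCCO2)/C=C(\C)[C@@H]1O[Si](C)(C)C(C)(C)C | intermediate
27 | tiglic acid | C/C=C(\C)C(=O)O | starting material
28 | tiglic 2,4,6-trichlorobenzoic mixed anhydride (not isolated) | C/C=C(\C)C(=O)OC(=O)c1c(Cl)cc(Cl)cc1Cl | intermediate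
29 | 6-O-tiglate of 26 | CC(C)(C)[Si](C)(C)O[C@@H]1[C@H](C(=C)CO[Si](C)(C)C(C)(C)C)[C@@H](OC(=O)/C(C)=C/C)C/C(C)=C\C2(OCCO2)/C=C(\C)[C@@H]1O[Si](C)(C)C(C)(C)C | intermediate
30 | (1(10)E,3Z)-8,9,12-trihydroxy-2-oxogermacra-1(10),3,11(13)-trien-6-yl tiglate | O[C@@H]1[C@H](C(=C)CO)[C@@H](OC(=O)/C(C)=C/C)C/C(C)=C\C(=O)/C=C(\C)[C@@H]1O | intermediate
31 | C-12 aldehyde (hydroxy enal) of 30 (not isolated) | O[C@@H]1[C@H](C(=C)C=O)[C@@H](OC(=O)/C(C)=C/C)C/C(C)=C\C(=O)/C=C(\C)[C@@H]1O | intermediate
32 | 12,8-lactol, mixture at C-12 (not isolated) | C=C1C(O)O[C@@H]2[C@H]1[C@@H](OC(=O)/C(C)=C/C)C/C(C)=C\C(=O)/C=C(\C)[C@@H]2O | intermediate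
33 | CNP0230565.2, (1(10)E,3Z,6S,7R,8R,9S)-9-hydroxy-2-oxo-6-tigloyloxygermacra-1(10),3,11(13)-trien-12,8-olide | C=C1C(=O)O[C@@H]2[C@H]1[C@@H](OC(=O)/C(C)=C/C)C/C(C)=C\C(=O)/C=C(\C)[C@@H]2O | target

Total step count: 21. Longest linear sequence: 18 steps (steps 1–3, then 7–21).

Steps most likely to fail

1. Step 17 (fragmentation). Once ketone 25 has formed, any alkoxide or amide still present may remove a proton at C-5 or C-7. That would move the C-3=C-4 olefin into conjugation, epimerise C-7 or eliminate the C-8 silyloxy group. Ionisation at C-1 may also be slow next to the ketal, which lengthens the exposure. The fallback sets out from 23. The tertiary hydroxyl is silylated (TMSOTf, 2,6-lutidine, CH2Cl2, −78 °C) to the C-6 trimethylsilyl ether of the mesylate F1. Anhydrous tetrabutylammonium fluoride in THF at −40 to 0 °C then releases the alkoxide, which fragments as it is formed with no amide base present. The route is rejoined at 25.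

2. Step 8 (quaternary C-10). The second deprotonation may be slow, because the C-10 hydrogen is shielded by the cis silyloxy group. Warming may then cause retro-aldol loss of the side chain or elimination of the C-9 silyloxy group. The fallback sets out from 13. Dess–Martin oxidation gives the 1,3-diketone F2, whose stabilised enolate is C-methylated under mild conditions (K2CO3, MeI, acetone, rt), again trans to the silyloxy group, to the methylated diketone F3. The 2-methylallyl Grignard/CeCl3 addition of step 9 is then run on F3. The ring carbonyl is the less shielded ketone, since the side-chain ketone lies between two fully substituted carbons. Addition from the methyl face gives 17 directly, so steps 9 and 10 are not needed.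

3. Step 18 (C-6 reduction). A conformational bias of the ten-membered ring (peripheral hydride attack) may override the catalyst and give poor facial selectivity or the wrong C-6 epimer. The fallback sets out from 25. The (6R)-alcohol F4 is made deliberately (NaBH4/CeCl3, MeOH, −78 °C, or the enantiomeric catalyst). It is esterified with tiglic acid 27 under Mitsunobu conditions (PPh3, diisopropyl azodicarboxylate, toluene, 0 °C). Inversion at C-6 gives tiglate 29, where the route is rejoined.

Further compounds
F1 | step 17 | C-6 O-trimethylsilyl ether of mesylate 23 | CC(C)(C)[Si](C)(C)O[C@@H]1[C@H](C(=C)CO[Si](C)(C)C(C)(C)C)[C@@]2(O[Si](C)(C)C)C/C(C)=C\C3(OCCO3)[C@@H](OS(C)(=O)=O)[C@]2(C)[C@@H]1O[Si](C)(C)C(C)(C)C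
F2 | step 8 | 1,3-diketone from 13 (C-1 ketone; C-10 enolisable, drawn in the keto form) | O=C1C(C(=C)CO[Si](C)(C)C(C)(C)C)=C[C@@H](O[Si](C)(C)C(C)(C)C)C1C(=O)C2(C=C)OCCO2
F3 | step 8 | C-10 methylated 1,3-diketone (methyl trans to the C-9 silyloxy group) | O=C1C(C(=C)CO[Si](C)(C)C(C)(C)C)=C[C@@H](O[Si](C)(C)C(C)(C)C)[C@@]1(C)C(=O)C2(C=C)OCCO2
F4 | step 18 | (6R)-epimer of alcohol 26 | CC(C)(C)[Si](C)(C)O[C@@H]1[C@H](C(=C)CO[Si](C)(C)C(C)(C)C)[C@H](O)C/C(C)=C\C2(OCCO2)/C=C(\C)[C@@H]1O[Si](C)(C)C(C)(C)C
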